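Z cannot become D in a single step: the scheme has no such arrow, and every D has first been X.

    X ⇌ G (K1 = 0.64, k1 = 0.088 /s)
    X → D (k2 = 0.016 /s)
    Z → X (k3 = 0.0083 /s)
    Z + L → Z.L (k4 = 0.0066 /M/s)
    Z + Z2 → Z.Z2 (k5 = 0.0019 /M/s)
    2 Z → Z2 (k6 = 0.0023 /M/s)

all flasks: Z 1.5 M; L 1.50 M

| charge | time |
|---|---|
| cedar | 2.5 min |
| larch | 4.0 min |
| ash | 6.0 min |

- in percentages every species weighs as the Z in it: one Z2 counts as two
- in percentages every species weighs as the Z in it: one Z.Z2 counts as three
- two of one species on the left: rate k times its square, two consumed each time
- run time (cedar): 2.5 min

* which of these there is most of at the end, counted by the Z in it, cedar (G / Z / Z2 / D / X)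
* which of these there is most of at the end, counted by the Z in it, larch (G / Z / Z2 / D / X)
* which of these there is most of at the end, counted by the Z in it, ash (G / Z / Z2 / D / X)
* final amount of the leader among these, as a percentage of the Z charged, in cedar
* final amount of the leader among these, as a percentage of the Z charged, in larch
* final amount of the leader among these, as a percentage of the Z charged, in ash

Two chemists dispute the leader. X and G trade with a relaxation half-life of 0.0512 min, and the drain side treats them as one ring pool (a pre-equilibrium) in which X holds 61.0 % of the rings. The pool therefore empties into D with a lifetime of 1.71 min: this drain lifetime, the mean wait of a ring in X and G before it becomes D, is the clock of the argument, and it is far longer than the relaxation.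

The dimer side argues from the start. Dimerisation then takes 27.5 % of the Z being lost, and Z2 has no pool to wait in, whereas cedar lasts 1.46 drain lifetimes. On that view Z2 should stand ahead of D in cedar.

I take the drain side and reckon by hand, leaving the step Z + Z2 aside. The dimer rate goes with [Z] squared, so its share sinks as Z is spent. I take the mid-course state, [Z] = 0.750 M and [L] = 1.20 M, where [L] is the charge less the starting share of the Z spent. There Z has a lifetime of 0.846 min, the ring share (the selectivity for X) is 42.1 %, and the dimer share is 17.5 %, less than at the start.

Rings pass through these two lifetimes in series, so I reckon that by the end of cedar 59.3 % of the ring share has reached D. That gives 25.0 % in cedar, more than the dimer share. Larch comes to 34.5 % and ash to 39.7 %.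

The forecast, the drain side's number, names D, D and D as leaders, at 25 %, 35 % and 41.5 %; its cedar figure is the same as mine, but its larch and ash figures are not. Its grounds: “X and G equilibrate quickly and then drain steadily into D”.

The simulation puts D ahead in cedar at 24.1 %, D in larch at 33.8 % and D in ash at 39.8 %; Z2 reads 14.8 % in cedar, less than D.

The dimer side's ground is the early flask: larch stopped at 1.0 min, 0.585 drain lifetimes in, holds more Z2 than D, 13.6 % against 8.31 %, with Z itself at 29.4 %. Ash has not come to rest: after 3.51 drain lifetimes, X and G together hold 3.00 % and Z holds 0.316 %. Left until 60.0 min, ash reads 0 % of Z and 42.9 % of D, which is 3.1 percentage points higher.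

(The constants belong to no real substance.)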